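(The numbers of this flask were set for the occasion, and the outcome is calculated.)

In this closed flask each step turns one molecule into one molecule, so the six forms together add up, at each moment, to the 0.073 M of substrate charged.

substrate 0.073 M; time 4.0 h

    substrate ⇌ isomer of the product A (K1 = 17.0, k1 = 0.0106 s⁻¹)
    substrate ⇌ third isomer (K2 = 1.2, k2 = 0.0281 s⁻¹)
    target ⇌ isomer of the product B (K3 = 0.987, k3 = 0.0163 s⁻¹)
    substrate ⇌ target (K4 = 11, k4 = 0.0298 s⁻¹)
    substrate ⇌ dormant form (K5 = 2.75, k5 = 0.00134 s⁻¹)

- the reaction counts as stopped when no species that holds the substrate changes by six tenths of a point or more over the second half of the time
- run time (flask): 4.0 h

* the state of affairs at 4.0 h: stopped, and by what, or still going (forward and back rates have come level / all of the substrate has reacted / it is still moving)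
* target at 4.0 h, in percent of the substrate charged
* isomer of the product A at 4.0 h, in percent of the substrate charged

I began by turning the constants into times. Each k here is a forward constant, and the back constant is k divided by K, so that forward and back match when the right-hand form stands at K times the left-hand one. Forward, substrate went quickly: its half-life by step 4 alone, the way back not counted, was 0.39 min. The wait lay in the returns. The return from dormant form, by its back rate alone, had a half-life of 23.7 min, longer than the 18.5 min from isomer of the product A and the other returns, each reckoned the same way. The run held 10.1 such half-lives, so I committed to forward and back rates coming level before the end.

With the rates level, the invariant gave the amounts, under thermodynamic control. I counted substrate as one part, isomer of the product A as K1 parts, third isomer as K2, target as K4, dormant form as K5, and isomer of the product B, standing behind target, as K3 times K4. The total of these parts is the weight sum 43.8, and a form's share of the charge is its parts divided by that sum. That gave target 25.1% and isomer of the product A 38.8%.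

The forecast gave the same: forward and back rates have come level, target 25.1%, isomer of the product A 38.8%, on the ground that “over 4 h the system is effectively at equilibrium”.

The simulation gave: forward and back rates have come level, target 25.1%, isomer of the product A 38.8%, and the largest move over the second half was 0.032 percentage points. The weight sum also served for dormant form in this flask: 2.75 parts in 43.8 make 6.28%, and the reading was 6.28%. The sum holds no concentration, so for the neighbour flask charged at 0.29 M it again gave substrate 2.28%, and that flask ended with 2.28%. The sum needs the way back: with the return of isomer of the product A to substrate struck out, this flask no longer ended level, and that isomer stood at 98.9% at 4.0 h.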